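**Assumption:** Atom numbers are those of the target (labdane numbering: ring A = C1–C5 and C10, ring B = C5–C10, methyls C18/C19 on C4, C20 on C10, C17 on C8, chain C11–C15 with C16 on C13). The bicyclic intermediates keep these numbers (verbenone C1–C7 = C7, C8, C9, C10, C5, C4, C6); only their systematic names use bicycloheptane locants. (1S,5S)-(−)-Verbenone and (S)-(−)-citronellol are taken as enantiopure commercial materials.

## The problem

Compound 23 is the diacetate of an ent-labd-7-ene-2,15-diol. It is a trans-fused decalin: ring A has a gem-dimethyl group at C4 and an equatorial acetoxy group at C2; ring B has the angular methyl C20 on quaternary C10, a trisubstituted C7=C8 alkene carrying C17, and at C9 a five-carbon chain with a methyl-bearing stereocentre at C13 and a terminal acetate. The hard carbons are in ring A: C4 and C10 are both fully substituted and flank the fusion carbon C5, so every ring bond to them is neopentylic. Of the five stereocentres, C5 and C10 define the trans fusion and the absolute series. Once they sit in a rigid decalin, the axial C20 methyl steers reagents at C9 to the opposite face, and the equatorial position at C2 is the thermodynamic one, so C9 and C2 can be set by substrate control. C13 is four bonds from the ring and cannot be controlled from it; it has to be brought in enantiopure. The C7=C8 alkene can migrate under acid to the tetrasubstituted or exocyclic position, C9 is epimerisable for as long as C8 is a carbonyl, and the two acetates tolerate neither enolate bases, hydrides nor organocopper reagents, so they must come last. The feature that opens the route is ring B itself: a six-membered ring with C20 on C10, oxygen at C8, the C5 stereocentre and the dimethylated C4 on C5 is the carbon framework of verbenone (1), in which C4 is additionally tied to C7 in a cyclobutane. Breaking that one strained bond under the push of the C8 carbonyl would place a tertiary cation at C4, where ring A has to close, and an enol derivative at C7=C8, where the alkene is needed.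

## Retrosynthesis

**Acetates last (23 from 21).** Both C–O acetate bonds are cut first, back to diol 22 and its bis-silyl ether 21. Silyl ethers are chosen because they survive every base, hydride and organometallic used earlier and fall together to fluoride, which does not disturb the C7=C8 alkene. The forward steps are routine.

**C8–C17 (21 from 19).** The methyl group is cut from the alkene, leading to enol triflate 20 and 17-nor ketone 19. The neighbouring option, methyl addition to the ketone and dehydration, would give a mixture of the Δ7, Δ8 and exocyclic alkenes. The triflate fixes the double bond where the enolate was, and kinetic deprotonation of 19 can only reasonably occur at the C7 methylene, since C9 is a methine next to quaternary C10. The forward reaction must leave C9 untouched.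

**C9–C11 (19 from 10 and 15).** The chain is cut at the ring, giving enone 10 and aldehyde 15 by way of dienone 18. An SN2 alkylation with the corresponding iodide was the neighbouring cut; it was set aside because C9 is neopentylic and the electrophile unactivated, and because axial attack anti to C20 would give the wrong C9 epimer. An aldol addition to an unhindered aldehyde is fast even at such a carbon, and after dehydration the C9 configuration is made by hydrogenation from the face opposite C20. The precursor 10 has lost the chain and C13 and has only three stereocentres. The enone in 10 exists to block C7, so that base can act only at C9.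

**The chain (15 from 11).** C13 cannot be induced from the ring, so it is taken from (S)-citronellol (11), whose C1–C5 segment maps onto C15–C11. One carbon too many remains after cleavage of the alkene (aldehyde 13), so it is removed through enol ether 14. The forward steps ask only that the stereocentre, never α to a carbonyl, stays untouched.

**Redox adjustment of the bicycle (10 from 7).** Enone 10 is traced to silyl ether 9, alcohol 8 and keto enol ether 7. The C6=C7 alkene comes from a Saegusa–Ito oxidation of the C7=C8 silyl enol ether. The C2 stereocentre comes from a dissolving-metal reduction, which gives the equatorial alcohol where hydrides would give the axial one. Both steps depend on the two carbonyl carbons C2 and C8 being differentiated in 7, one as a ketone and one as a silyl enol ether. The silyl group is therefore tert-butyldimethylsilyl, which survives lithium in ammonia.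

**Ring A (7 from 6), the key disconnection.** The C3–C4 bond is cut and the C4–C7 bond re-formed, which turns the decalin 7 into the bicyclo[3.1.1]heptanone 6 with a silyloxyallyl arm on C10. The neighbouring cuts of ring A (C1–C10, C4–C5, or an aldol-type cut at C1–C2) would each require a quaternary carbon to be built intermolecularly or ring B to be assembled from scratch. This cut makes the most congested bond of ring A intramolecularly from a tertiary cation, pays for it with cyclobutane strain, and leaves C2 and C8 differentiated. The precursor has one ring fewer in the decalin sense and its stereocentres are those of the starting terpene plus C10. The forward reaction must ionise C4–C7 rather than C6–C7 and must alkylate the enol silane before the cation loses a proton.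

**The arm (6 from 1 and 2).** The C1–C10 bond is cut, giving verbenone (1) and allylmagnesium bromide (2) by way of diketone 5 and allyl ketone 4. Conjugate addition to 1 is known to occur anti to the gem-dimethyl bridge, which places the arm trans to C4 as the trans-decalin requires. A Wacker oxidation and a kinetic silylation of the methyl ketone turn the allyl group into the nucleophile. The forward sequence asks for 1,4- rather than 1,2-addition of an allyl metal and for enolisation of the methyl ketone in the presence of the ring ketone.

## Roads not taken

**Alternative 1:** The cut is the C1–C10 bond of ring A in a monocyclic ring-B precursor, β-keto ester A2, which already carries the C9 chain and the C8 methyl group and has a tetrasubstituted C5=C10 alkene. In the forward step Mn(OAc)3 oxidises the β-keto ester to its C1 radical, which adds to C10 and closes ring A, and Cu(OAc)2 oxidises the resulting C5 radical to the C5=C6 alkene of A1.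
- Merits: oxidative radical cyclisations of unsaturated β-keto esters are an established way to make six-membered rings with quaternary carbons; the adjacent C9 stereocentre can steer the new C10 centre; the chain and C13 are present from the start.
- Weak points: A1 has its unsaturation at C5=C6 and a saturated, stereogenic C8, whereas 23 needs H5 and a C7=C8 alkene. Hydrogenation could deliver H5 anti to C20, but ring B would then hold no functional group from which the C7=C8 alkene could be regenerated regioselectively, and moving the alkene by acid equilibration cannot be steered. The C1 ester has to be excised, the C8 stereocentre is built only to be destroyed, and A2 needs a long preparation.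
- Comparison: this road is better in that its key step is known chemistry and no late C9–C11 coupling is needed. The chosen plan sets against this a ring B whose oxygen sits at C8, from which both C17 and the alkene follow regiospecifically, and a shorter sequence.

**Alternative 2:** The cut is made at C10–C20 and C9–C20: the angular methyl is treated as one carbon of a cyclopropane across C9–C10. In the forward step Et2Zn and CH2I2 deliver a methylene to the tetrasubstituted C9=C10 alkene of allylic alcohol A4 on the face of the C8 hydroxyl (directed Simmons–Smith reaction), giving A3. Oxidation to the cyclopropyl ketone and reductive cleavage of C9–C20 would then reveal C20 and a C8=C9 enolate.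
- Merits: every operation is well known, the directed cyclopropanation is dependable even on fully substituted alkenes, and the reductive opening gives a regiodefined C9 enolate. In this respect the road is clearly better than the chosen plan, which must spend a Saegusa–Ito oxidation to block C7.
- Weak points: nothing in A4 comes from the chiral pool, so the absolute configuration needs an enantioselective step. The cyclopropane must end up trans to H5, which requires the C8 carbinol to be set in a 1,4-relationship to C5 across ring B. The aromatic precursor with a benzylic quaternary carbon and oxygen at C2 must be made and dearomatised. Trapping the enolate with an unactivated halide at neopentylic C9 is capricious, and axial attack anti to C20 would give the unnatural C9 epimer.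
- Comparison: against the better enolate regiocontrol the chosen plan sets C5 and C10 bought with 1, ring A with its gem-dimethyl group and C2 oxygen formed in one step, and a C9–C11 bond made by aldol addition.

**Alternative 3:** Both ring-A bonds to the fusion carbons, C1–C10 and C4–C5, are cut, which leads to 2,6-dimethylbenzoquinone A6 and silyloxy diene A7. In the forward step a chiral titanium Lewis acid (TiCl2(OiPr)2 with BINOL) would promote the Diels–Alder reaction at the methyl-bearing C5=C10 double bond of A6, and basic work-up would epimerise C5 to give the trans-fused enedione A5.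
- Merits: two achiral commercial components give the whole decalin in one step, the absolute configuration comes from a catalyst, and the untouched half of the quinone already holds the C8 methyl group on a C7=C8 double bond. In convergence and in this unit the road is better than the chosen plan, which needs two steps for it.
- Weak points: A7 has two methyl groups on its reacting terminus, one necessarily cis, which disfavours the s-cis conformer, and the dienophile carbon C10 becomes quaternary; enantioselective quinone cycloadditions are not established for such a hindered pair. A5 then carries oxygen at C6, where the target has none, and a carbonyl at C9, where the target has hydrogen and the chain. Chain addition at C9 in the presence of the C6 carbonyl, stereoselective removal of the resulting tertiary oxygen next to C10, deoxygenation at C6 and adjustment at C2 add up to a long redox sequence.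
- Comparison: against the higher convergence the chosen plan sets carbons that arrive at or near their final oxidation level, a C9 that is functionalised as an enolisable position rather than defunctionalised, and absolute configuration taken from the chiral pool.

Key step: step 4

## Route

Step 1
Reactants: 1 (1S,5S)-(−)-verbenone; 2 allylmagnesium bromide
Product: 4 (1S,4S,5S)-4-allyl-4,6,6-trimethylbicyclo[3.1.1]heptan-2-one (allyl group anti to the gem-dimethyl bridge), via silyl enol ether 3 (not isolated)
Conditions: CuBr·SMe2 (1.2 equiv), LiCl, 2 (1.2 equiv), THF, −78 °C; TMSCl, then 1, −78 °C; 1 M HCl work-up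
Reagents that add atoms: none
Why: Conjugate allylation of a β,β-disubstituted enone with a preformed allylcopper reagent and TMSCl, conditions that suppress the 1,2-addition usual for allyl Grignard reagents; the enolate is trapped as silyl enol ether 3 and hydrolysed on work-up. The reagent reaches C10 from the face opposite the gem-dimethyl bridge, the established sense for additions to verbenone, which sets the quaternary C10 centre with the arm trans to C4.

Step 2
Reactants: 4 (1S,4S,5S)-4-allyl-4,6,6-trimethylbicyclo[3.1.1]heptan-2-one
Product: 5 (1S,4S,5S)-4,6,6-trimethyl-4-(2-oxopropyl)bicyclo[3.1.1]heptan-2-one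
Conditions: PdCl2 (10 mol%), CuCl, O2 (1 atm), DMF/H2O, rt
Reagents that add atoms: water, O
Why: Wacker–Tsuji oxidation; Markovnikov oxypalladation of the monosubstituted alkene gives the methyl ketone (C2 carbonyl, C3 methyl). The hindered ring ketone and the cyclobutane are expected to be inert to the nearly neutral medium.

Step 3
Reactants: 5 (1S,4S,5S)-4,6,6-trimethyl-4-(2-oxopropyl)bicyclo[3.1.1]heptan-2-one
Product: 6 (1S,4S,5S)-4-[2-(tert-butyldimethylsilyloxy)prop-2-en-1-yl]-4,6,6-trimethylbicyclo[3.1.1]heptan-2-one
Conditions: LDA (1.05 equiv), THF, −78 °C, 5 added slowly; TBSOTf (1.1 equiv), −78 °C; Et3N, aq NaHCO3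
Reagents that add atoms: tert-butyldimethylsilyl trifluoromethanesulfonate (TBSOTf), CC(C)(C)[Si](C)(C)OS(=O)(=O)C(F)(F)F
Why: Kinetic enolisation and O-silylation; LDA should take a proton from the exposed C3 methyl rather than from neopentylic C1 or from C9, which is flanked by quaternary C10 and shielded by the bridge, while C7 cannot enolise (Bredt's rule). The silyl triflate traps the enolate at −78 °C before aldol addition or proton transfer; the tert-butyldimethylsilyl group is chosen because it is relayed to C8 in step 4 and must survive step 5.

Step 4
Reactants: 6 (1S,4S,5S)-4-[2-(tert-butyldimethylsilyloxy)prop-2-en-1-yl]-4,6,6-trimethylbicyclo[3.1.1]heptan-2-one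
Product: 7 (5R,10R)-8-(tert-butyldimethylsilyloxy)-4,4,10-trimethyl-Δ7-octalin-2-one (trans-fused; C2 ketone; C7=C8 silyl enol ether)
Conditions: TBSOTf (10 mol%), 2,6-di-tert-butyl-4-methylpyridine (5 mol%), CH2Cl2, −78 → 0 °C; Et3N quench
Reagents that add atoms: none
Why: Proposed new method: TBSOTf reversibly silylates the C8 carbonyl; in the silyloxycarbenium ion the strained C4–C7 bond, held out of the carbonyl plane by the bicycle, breaks to give the C7=C8 silyl enol ether and a tertiary cation at C4, which the pendant enol silane captures through C3 to form C3–C4 and ring A, and the C2 silyloxycarbenium ion then passes its silyl group to triflate or to the next molecule of 6, so the silyl Lewis acid turns over. The closest known reaction types are the Lewis-acid or iodosilane opening of the cyclobutane of nopinone-type ketones to cyclohexenyl enol derivatives with a tertiary cationic or halide centre, and the Lewis-acid-mediated α-tert-alkylation of silyl enol ethers by tertiary halides; their fusion into one catalytic cascade with an internal enol silane has not been shown. Ring A closes in a 6-(enolendo)-exo-tet mode, which Baldwin's rules for enolates allow. No stereocentre is created: C5 and C10 come unchanged from 1, and because the C1 arm and C4 are trans on ring B both can be equatorial in the half-chair, so only the trans-fused decalin can form, while C7 becomes trigonal. The step needs cleavage of C4–C7 and not C6–C7, which is secured because only the former gives a tertiary cation, both bonds being equally placed for overlap. It also needs C-alkylation to outrun proton loss from C4, which the six-membered reach of the nucleophilic 1,1-disubstituted enol silane and the low temperature should favour, with the hindered pyridine keeping adventitious triflic acid from desilylating the arm. Addition of the arm to the activated C8 carbonyl would give a bridged silyl aldolate pressed against the C6 methylene; it is expected to be reversible and to drain into the irreversible, strain-releasing alkylation.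

Step 5
Reactants: 7 (5R,10R)-8-(tert-butyldimethylsilyloxy)-4,4,10-trimethyl-Δ7-octalin-2-one
Product: 8 (2R,5R,10S)-8-(tert-butyldimethylsilyloxy)-4,4,10-trimethyl-Δ7-octalin-2-ol (equatorial hydroxyl, trans to C20)
Conditions: Li, NH3(l)/THF, t-BuOH, −78 °C; solid NH4Cl
Reagents that add atoms: none
Why: Dissolving-metal reduction of a ketone gives the thermodynamically preferred equatorial alcohol, whereas hydride reagents would attack C2 away from the two syn-axial methyl groups on C4 and C10 and give the axial epimer; this sets C2. The silyl enol ether is not reduced and keeps C8 masked, so the two carbonyl carbons delivered in different forms by step 4 stay distinguished.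

Step 6
Reactants: 8 (2R,5R,10S)-8-(tert-butyldimethylsilyloxy)-4,4,10-trimethyl-Δ7-octalin-2-ol
Product: 9 (2R,5R,10S)-2,8-bis(tert-butyldimethylsilyloxy)-4,4,10-trimethyl-Δ7-octalin (C2 silyl ether, C7=C8 silyl enol ether)
Conditions: TBSCl, imidazole, DMF, rt
Reagents that add atoms: tert-butyldimethylsilyl chloride (TBSCl), CC(C)(C)[Si](C)(C)Cl
Why: Standard silylation of a secondary alcohol; the imidazole buffer should leave the silyl enol ether intact.

Step 7
Reactants: 9 (2R,5R,10S)-2,8-bis(tert-butyldimethylsilyloxy)-4,4,10-trimethyl-Δ7-octalin
Product: 10 (2R,5R,10S)-2-(tert-butyldimethylsilyloxy)-4,4,10-trimethyl-Δ6-octalin-8-one (trans-fused C6=C7–C8=O enone)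
Conditions: Pd(OAc)2 (1.1 equiv), MeCN, rt
Reagents that add atoms: none
Why: Saegusa–Ito oxidation; the palladium enolate formed at C7 from the silyl enol ether loses H6 by β-hydride elimination to give the C6=C7 enone. The enone removes C7 as an enolisable position, so base can act only at C9 in step 12.

Step 8
Reactants: 11 (S)-(−)-citronellol
Product: 12 (S)-tert-butyl[(3,7-dimethyloct-6-en-1-yl)oxy]diphenylsilane
Conditions: TBDPSCl, imidazole, DMF, rt
Reagents that add atoms: tert-butyldiphenylsilyl chloride (TBDPSCl), CC(C)(C)[Si](Cl)(c1ccccc1)c1ccccc1
Why: Standard silylation of a primary alcohol; the robust silyl ether carries the future C15 oxygen to the end and falls with the C2 silyl ether in step 16.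

Step 9
Reactants: 12 (S)-tert-butyl[(3,7-dimethyloct-6-en-1-yl)oxy]diphenylsilane
Product: 13 (S)-6-(tert-butyldiphenylsilyloxy)-4-methylhexanal
Conditions: O3, CH2Cl2, −78 °C; PPh3
Reagents that add atoms: ozone, [O-][O+]=O
Why: Ozonolysis of the trisubstituted alkene with reductive work-up gives the aldehyde and acetone; the stereocentre (later C13) is remote and untouched.

Step 10
Reactants: 13 (S)-6-(tert-butyldiphenylsilyloxy)-4-methylhexanal
Product: 14 (S)-1-(tert-butyldimethylsilyloxy)-6-(tert-butyldiphenylsilyloxy)-4-methylhex-1-ene (E/Z mixture)
Conditions: TBSOTf, Et3N, CH2Cl2, 0 °C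
Reagents that add atoms: tert-butyldimethylsilyl trifluoromethanesulfonate (TBSOTf), CC(C)(C)[Si](C)(C)OS(=O)(=O)C(F)(F)F
Why: Soft enolisation of an aldehyde with a silyl triflate and an amine gives the silyl enol ether; its geometry is irrelevant because the double bond is cleaved in the next step.

Step 11
Reactants: 14 (S)-1-(tert-butyldimethylsilyloxy)-6-(tert-butyldiphenylsilyloxy)-4-methylhex-1-ene
Product: 15 (R)-5-(tert-butyldiphenylsilyloxy)-3-methylpentanal
Conditions: O3, CH2Cl2, −78 °C; PPh3
Reagents that add atoms: ozone, [O-][O+]=O
Why: Ozonolysis of the electron-rich enol ether removes one carbon as a silyl formate, a standard one-carbon degradation of an aldehyde. The new aldehyde carbon is C11, and the stereocentre, now β to the carbonyl, cannot epimerise.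

Step 12
Reactants: 10 (2R,5R,10S)-2-(tert-butyldimethylsilyloxy)-4,4,10-trimethyl-Δ6-octalin-8-one; 15 (R)-5-(tert-butyldiphenylsilyloxy)-3-methylpentanal
Product: 18 (2R,5R,10R,13S)-2-(tert-butyldimethylsilyloxy)-15-(tert-butyldiphenylsilyloxy)-17-norlabda-6,9(11)-dien-8-one (C9=C11 geometry not controlled), via lithium aldolate 16 (not isolated), via mesylate 17 (not isolated)
Conditions: LDA, THF, −78 °C; 15; MsCl, −78 → 0 °C; DBU, rt
Reagents that add atoms: none
Why: Directed aldol condensation; LDA deprotonates the enone kinetically at the α′ carbon C9 (C7 is vinylic, γ-H5 is tertiary and hindered), the enolate adds to the unhindered aldehyde to form C9–C11, and mesylation with E1cB elimination in the same flask removes the aldol oxygen. Addition to an aldehyde is used instead of SN2 alkylation because C9 is neopentylic; the C9/C11 configurations and the alkene geometry are erased in step 13.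

Step 13
Reactants: 18 (2R,5R,10R,13S)-2-(tert-butyldimethylsilyloxy)-15-(tert-butyldiphenylsilyloxy)-17-norlabda-6,9(11)-dien-8-one
Product: 19 (2R,5R,9S,10R,13S)-2-(tert-butyldimethylsilyloxy)-15-(tert-butyldiphenylsilyloxy)-17-norlabdan-8-one (H9 trans to C20, chain equatorial)
Conditions: H2 (1 atm), 10% Pd/C, EtOAc, rt
Reagents that add atoms: none
Why: Heterogeneous hydrogenation saturates the ring enone alkene and the exocyclic alkylidene; hydrogen should reach C9 from the face opposite the axial C20 methyl on the adjacent carbon, which leaves the chain equatorial and cis to C20 (the natural C9 configuration), the epimer also expected to be somewhat favoured at equilibrium. Ketone and silyl ethers are inert.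

Step 14
Reactants: 19 (2R,5R,9S,10R,13S)-2-(tert-butyldimethylsilyloxy)-15-(tert-butyldiphenylsilyloxy)-17-norlabdan-8-one
Product: 20 (2R,5R,9S,10R,13S)-2-(tert-butyldimethylsilyloxy)-15-(tert-butyldiphenylsilyloxy)-17-norlabd-7-en-8-yl trifluoromethanesulfonate
Conditions: KHMDS, THF, −78 °C; PhNTf2, −78 → 0 °C
Reagents that add atoms: N-phenylbis(trifluoromethanesulfonimide) (PhNTf2), O=S(=O)(N(c1ccccc1)S(=O)(=O)C(F)(F)F)C(F)(F)F
Why: Kinetic enolisation with a hindered amide base occurs at the C7 methylene and not at the C9 methine next to quaternary C10, and the triflimide traps the enolate as the Δ7 enol triflate. C9 is not deprotonated, so its configuration is kept.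

Step 15
Reactants: 20 (2R,5R,9S,10R,13S)-2-(tert-butyldimethylsilyloxy)-15-(tert-butyldiphenylsilyloxy)-17-norlabd-7-en-8-yl trifluoromethanesulfonate
Product: 21 (2R,5R,9R,10R,13S)-2-(tert-butyldimethylsilyloxy)-15-(tert-butyldiphenylsilyloxy)labd-7-ene
Conditions: Me2CuLi (from CuI and MeLi), THF/Et2O, −15 → 0 °C
Reagents that add atoms: lithium dimethylcuprate (Me2CuLi), [Li+].C[Cu-]C
Why: Cuprate coupling of an enol triflate replaces the triflate by methyl (C17) without moving the double bond, and no acid that could isomerise the trisubstituted alkene is involved.

Step 16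
Reactants: 21 (2R,5R,9R,10R,13S)-2-(tert-butyldimethylsilyloxy)-15-(tert-butyldiphenylsilyloxy)labd-7-ene
Product: 22 (2R,5R,9R,10R,13S)-labd-7-ene-2,15-diol
Conditions: TBAF, THF, 50 °C
Reagents that add atoms: none
Why: Fluoride cleaves both silyl ethers; the conditions leave the C7=C8 alkene in place.

Step 17
Reactants: 22 (2R,5R,9R,10R,13S)-labd-7-ene-2,15-diol
Product: 23 (2R,5R,9R,10R,13S)-labd-7-ene-2,15-diyl diacetate
Conditions: Ac2O, pyridine, DMAP (cat.), CH2Cl2, rt
Reagents that add atoms: acetic anhydride, CC(=O)OC(C)=O
Why: Acylation of the primary and the equatorial secondary alcohol under nucleophilic catalysis; the acetates come last because none of the earlier bases, hydrides or organometallics would tolerate them.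

## Compound list

1 | (1S,5S)-(−)-verbenone, (1S,5S)-4,6,6-trimethylbicyclo[3.1.1]hept-3-en-2-one | O=C1C=C(C)[C@@H]2C[C@H]1C2(C)C | starting material
2 | allylmagnesium bromide | C=CC[Mg]Br | starting material
3 | trimethylsilyl enol ether of 4 (C8–OSiMe3, C8=C9; allyl anti to the gem-dimethyl bridge) | C[Si](C)(C)OC1=C[C@](C)(CC=C)[C@@H]2C[C@H]1C2(C)C | intermediate
4 | (1S,4S,5S)-4-allyl-4,6,6-trimethylbicyclo[3.1.1]heptan-2-one | O=C1C[C@](C)(CC=C)[C@@H]2C[C@H]1C2(C)C | intermediate
5 | (1S,4S,5S)-4,6,6-trimethyl-4-(2-oxopropyl)bicyclo[3.1.1]heptan-2-one | O=C1C[C@](C)(CC(C)=O)[C@@H]2C[C@H]1C2(C)C | intermediate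
6 | (1S,4S,5S)-4-[2-(tert-butyldimethylsilyloxy)prop-2-en-1-yl]-4,6,6-trimethylbicyclo[3.1.1]heptan-2-one | O=C1C[C@](C)(CC(=C)O[Si](C)(C)C(C)(C)C)[C@@H]2C[C@H]1C2(C)C | intermediate
7 | (5R,10R)-8-(tert-butyldimethylsilyloxy)-4,4,10-trimethyl-Δ7-octalin-2-one, trans-fused, [(4aR,8aR)-7-(tert-butyldimethylsilyloxy)-4,4,8a-trimethyl-3,4,4a,5,8,8a-hexahydronaphthalen-2(1H)-one] | CC(C)(C)[Si](C)(C)OC1=CC[C@@H]2C(C)(C)CC(=O)C[C@@]2(C)C1 | intermediate
8 | (2R,5R,10S)-8-(tert-butyldimethylsilyloxy)-4,4,10-trimethyl-Δ7-octalin-2-ol, trans-fused, equatorial hydroxyl | CC(C)(C)[Si](C)(C)OC1=CC[C@@H]2C(C)(C)C[C@@H](O)C[C@@]2(C)C1 | intermediate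
9 | (2R,5R,10S)-2,8-bis(tert-butyldimethylsilyloxy)-4,4,10-trimethyl-Δ7-octalin, trans-fused | CC(C)(C)[Si](C)(C)OC1=CC[C@@H]2C(C)(C)C[C@@H](O[Si](C)(C)C(C)(C)C)C[C@@]2(C)C1 | intermediate
10 | (2R,5R,10S)-2-(tert-butyldimethylsilyloxy)-4,4,10-trimethyl-Δ6-octalin-8-one, trans-fused | O=C1C=C[C@@H]2C(C)(C)C[C@@H](O[Si](C)(C)C(C)(C)C)C[C@@]2(C)C1 | intermediate
11 | (S)-(−)-citronellol, (S)-3,7-dimethyloct-6-en-1-ol | OCC[C@@H](C)CCC=C(C)C | starting material
12 | (S)-tert-butyl[(3,7-dimethyloct-6-en-1-yl)oxy]diphenylsilane | CC(C)(C)[Si](c1ccccc1)(c1ccccc1)OCC[C@@H](C)CCC=C(C)C | intermediate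
13 | (S)-6-(tert-butyldiphenylsilyloxy)-4-methylhexanal | CC(C)(C)[Si](c1ccccc1)(c1ccccc1)OCC[C@@H](C)CCC=O | intermediate
14 | (S)-1-(tert-butyldimethylsilyloxy)-6-(tert-butyldiphenylsilyloxy)-4-methylhex-1-ene, E/Z mixture | CC(C)(C)[Si](c1ccccc1)(c1ccccc1)OCC[C@@H](C)CC=CO[Si](C)(C)C(C)(C)C | intermediate
15 | (R)-5-(tert-butyldiphenylsilyloxy)-3-methylpentanal | CC(C)(C)[Si](c1ccccc1)(c1ccccc1)OCC[C@@H](C)CC=O | intermediate
16 | lithium aldolate from 10 and 15 (C9–C11 bond, O-lithiated at C11; mixture at C9 and C11) | O=C1C=C[C@@H]2C(C)(C)C[C@@H](O[Si](C)(C)C(C)(C)C)C[C@@]2(C)C1C([O-])C[C@H](C)CCO[Si](c1ccccc1)(c1ccccc1)C(C)(C)C.[Li+] | intermediate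
17 | C11 methanesulfonate of the aldol adduct (mixture at C9 and C11) | O=C1C=C[C@@H]2C(C)(C)C[C@@H](O[Si](C)(C)C(C)(C)C)C[C@@]2(C)C1C(OS(C)(=O)=O)C[C@H](C)CCO[Si](c1ccccc1)(c1ccccc1)C(C)(C)C | intermediate
18 | (2R,5R,10R,13S)-2-(tert-butyldimethylsilyloxy)-15-(tert-butyldiphenylsilyloxy)-17-norlabda-6,9(11)-dien-8-one, C9=C11 geometry not defined | O=C1C=C[C@@H]2C(C)(C)C[C@@H](O[Si](C)(C)C(C)(C)C)C[C@@]2(C)C1=CC[C@H](C)CCO[Si](c1ccccc1)(c1ccccc1)C(C)(C)C | intermediate
19 | (2R,5R,9S,10R,13S)-2-(tert-butyldimethylsilyloxy)-15-(tert-butyldiphenylsilyloxy)-17-norlabdan-8-one | O=C1CC[C@@H]2C(C)(C)C[C@@H](O[Si](C)(C)C(C)(C)C)C[C@@]2(C)[C@@H]1CC[C@H](C)CCO[Si](c1ccccc1)(c1ccccc1)C(C)(C)C | intermediate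
20 | (2R,5R,9S,10R,13S)-2-(tert-butyldimethylsilyloxy)-15-(tert-butyldiphenylsilyloxy)-17-norlabd-7-en-8-yl trifluoromethanesulfonate | O=S(=O)(OC1=CC[C@@H]2C(C)(C)C[C@@H](O[Si](C)(C)C(C)(C)C)C[C@@]2(C)[C@@H]1CC[C@H](C)CCO[Si](c1ccccc1)(c1ccccc1)C(C)(C)C)C(F)(F)F | intermediate
21 | (2R,5R,9R,10R,13S)-2-(tert-butyldimethylsilyloxy)-15-(tert-butyldiphenylsilyloxy)labd-7-ene | CC1=CC[C@@H]2C(C)(C)C[C@@H](O[Si](C)(C)C(C)(C)C)C[C@@]2(C)[C@@H]1CC[C@H](C)CCO[Si](c1ccccc1)(c1ccccc1)C(C)(C)C | intermediate
22 | (2R,5R,9R,10R,13S)-labd-7-ene-2,15-diol | CC1=CC[C@@H]2C(C)(C)C[C@@H](O)C[C@@]2(C)[C@@H]1CC[C@H](C)CCO | intermediate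
23 | (2R,5R,9R,10R,13S)-labd-7-ene-2,15-diyl diacetate (CNP0220683.1) | CC(=O)OCC[C@@H](C)CC[C@@H]1C(C)=CC[C@@H]2C(C)(C)C[C@@H](OC(C)=O)C[C@@]12C | target

## Step count and risk

Total: 17 steps. Longest linear sequence: 13 steps (steps 1–7 and 12–17 from 1). The side-chain aldehyde 15 takes four steps (8–11) from 11.

**Step 4 (key step, Proposed new method).**
- What may go wrong: catalytic silyl triflate may not activate the hindered C8 carbonyl enough for ionisation; the C4 cation may lose a proton to an isopropenyl group faster than it is captured; the arm may add to the activated C8 carbonyl and stay there; traces of acid may desilylate the arm before the cation forms.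
- Fallback (known chemistry, the two events separated): starting from 6, iodotrimethylsilane in CH2Cl2 opens the cyclobutane as it does in nopinone-type ketones, giving the tertiary iodide with a C7=C8 trimethylsilyl enol ether, F1. C8 is then no longer a carbonyl, so the aldol diversion is closed. Ionisation of the tertiary iodide with ZnI2 in CH2Cl2 at low temperature, in the manner of the Lewis-acid-mediated α-tert-alkylation of silyl enol ethers by tertiary halides, closes ring A to the C8 trimethylsilyl enol ether F2. Mild aqueous acid gives trans-4,4,10-trimethyldecalin-2,8-dione F3. Kinetic enolisation of F3 with LDA should occur at C7, the only α-methylene not next to a quaternary carbon, and TBSOTf returns the route to 7.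

**Step 3.**
- What may go wrong: competing deprotonation at C9 of the ring ketone, or double silylation, would give enol silanes in which C8 can no longer be activated; equilibration of the lithium enolate before trapping would have the same effect.
- Fallback (C8 is taken out of the competition by a redox detour): starting from 4, NaBH4 in MeOH reduces the ring ketone to the C8 alcohol F4 (hydride from the face away from the gem-dimethyl bridge; the epimer ratio is immaterial). Wacker oxidation as in step 2 gives hydroxy ketone F5, and TMSCl/Et3N gives the trimethylsilyl ether F6. LDA then TBSOTf, now with a single carbonyl present, gives the silyl enol ether F7. K2CO3 in MeOH at 0 °C removes only the trimethylsilyl ether to give alcohol F8, and Dess–Martin periodinane buffered with pyridine oxidises C8, returning the route to 6.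

**Step 1.**
- What may go wrong: direct addition of the allyl metal to the C8 carbonyl instead of conjugate addition, or slow addition at the hindered β-carbon with loss of reagent.
- Fallback (the 1,2-adduct is made on purpose and rearranged): starting from 1 and 2 without copper, addition in THF at −78 °C from the face away from the bridge gives the tertiary bis-allylic alcohol F9. Anionic oxy-Cope rearrangement (KH, 18-crown-6, THF) moves the allyl group suprafacially to C10 on the same face, and protonation of the enolate returns the route to 4.

**Step 12.**
- What may go wrong: equilibration of the kinetic C9 enolate to the extended dienolate through H5, reversal of the aldol addition during mesylation, or incomplete elimination.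
- Fallback (C9–C11 by alkylation instead of aldol condensation): starting from 15, NaBH4 gives (S)-5-(tert-butyldiphenylsilyloxy)-3-methylpentan-1-ol F10, and I2/PPh3/imidazole gives the (R)-iodide F11. The lithium enolate of 10 (LDA, THF/HMPA) is alkylated with F11, anti to C20, to give the C9-alkylated enone F12 with the chain axial. Hydrogenation (H2, Pd/C) gives the saturated C9 epimer F13, and equilibration with NaOMe in MeOH, expected to favour the equatorial chain, returns the route to 19; the axial epimer would be recycled.

**Step 13.**
- What may go wrong: delivery of hydrogen to C9 from the C20 face (poor facial selectivity), or incomplete reduction of the hindered alkylidene.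
- Fallback (hydride and proton delivered separately): starting from 18, conjugate reduction with [(Ph3P)CuH]6 in wet toluene places hydride at C6 and C11, and the proton then reaches C9 from the face away from C20, returning the route to 19 without a new isolated compound.

## Further compounds

F1 | step 4 | tertiary iodide from ring opening of 6: C4–I, C7=C8 trimethylsilyl enol ether, C10 arm as tert-butyldimethylsilyl enol ether | C[Si](C)(C)OC1=CC[C@H](C(C)(C)I)[C@@](C)(CC(=C)O[Si](C)(C)C(C)(C)C)C1
F2 | step 4 | (5R,10R)-4,4,10-trimethyl-8-(trimethylsilyloxy)-Δ7-octalin-2-one, trans-fused | C[Si](C)(C)OC1=CC[C@@H]2C(C)(C)CC(=O)C[C@@]2(C)C1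
F3 | step 4 | (5R,10R)-4,4,10-trimethyl-trans-decalin-2,8-dione | O=C1CC[C@@H]2C(C)(C)CC(=O)C[C@@]2(C)C1
F4 | step 3 | C8 alcohol of 4 (hydroxyl syn to the gem-dimethyl bridge), 4-allyl-4,6,6-trimethylbicyclo[3.1.1]heptan-2-ol | O[C@H]1C[C@](C)(CC=C)[C@@H]2C[C@H]1C2(C)C
F5 | step 3 | 1-(2-hydroxy-4,6,6-trimethylbicyclo[3.1.1]heptan-4-yl)propan-2-one, same configuration as F4 | O[C@H]1C[C@](C)(CC(C)=O)[C@@H]2C[C@H]1C2(C)C
F6 | step 3 | trimethylsilyl ether of F5 | C[Si](C)(C)O[C@H]1C[C@](C)(CC(C)=O)[C@@H]2C[C@H]1C2(C)C
F7 | step 3 | tert-butyldimethylsilyl enol ether (C2=C3) of F6 | C[Si](C)(C)O[C@H]1C[C@](C)(CC(=C)O[Si](C)(C)C(C)(C)C)[C@@H]2C[C@H]1C2(C)C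
F8 | step 3 | C8 alcohol corresponding to 6 | O[C@H]1C[C@](C)(CC(=C)O[Si](C)(C)C(C)(C)C)[C@@H]2C[C@H]1C2(C)C
F9 | step 1 | 2-allyl-4,6,6-trimethylbicyclo[3.1.1]hept-3-en-2-ol (allyl anti to the gem-dimethyl bridge) | O[C@@]1(CC=C)C=C(C)[C@@H]2C[C@H]1C2(C)C
F10 | step 12 | (S)-5-(tert-butyldiphenylsilyloxy)-3-methylpentan-1-ol | CC(C)(C)[Si](c1ccccc1)(c1ccccc1)OCC[C@@H](C)CCO
F11 | step 12 | (R)-tert-butyl[(5-iodo-3-methylpentyl)oxy]diphenylsilane | CC(C)(C)[Si](c1ccccc1)(c1ccccc1)OCC[C@@H](C)CCI
F12 | step 12 | C9-alkylated enone, chain axial and trans to C20 (C9 epimer of the natural series), 2-(tert-butyldimethylsilyloxy)-15-(tert-butyldiphenylsilyloxy)-17-norlabd-6-en-8-one | O=C1C=C[C@@H]2C(C)(C)C[C@@H](O[Si](C)(C)C(C)(C)C)C[C@@]2(C)[C@H]1CC[C@H](C)CCO[Si](c1ccccc1)(c1ccccc1)C(C)(C)C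
F13 | step 12 | C9 epimer of 19 (chain axial) | O=C1CC[C@@H]2C(C)(C)C[C@@H](O[Si](C)(C)C(C)(C)C)C[C@@]2(C)[C@H]1CC[C@H](C)CCO[Si](c1ccccc1)(c1ccccc1)C(C)(C)C
F0 | step 13 | none | none
A1 | alternative 1 | bicyclic β-keto ester from the oxidative radical cyclisation (quaternary C10, C2 ketone, C1 methyl ester, C5=C6 alkene, 15-O-benzyl chain) | c1ccccc1COCC[C@@H](C)CC[C@@H]1[C@@H](C)CC=C2C(C)(C)CC(=O)[C@H](C(=O)OC)[C@@]12C
A2 | alternative 1 | monocyclic β-keto ester precursor with C5=C10 alkene | c1ccccc1COCC[C@@H](C)CC[C@@H]1[C@@H](C)CCC(C(C)(C)CC(=O)CC(=O)OC)=C1C
A3 | alternative 2 | 9,10-methano cyclopropyl carbinol (C20 syn to the C8 hydroxyl, trans to H5) | O[C@@H]1CC[C@@H]2C(C)(C)C[C@@H](O[Si](C)(C)C(C)(C)C)C[C@]23C[C@H]13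
A4 | alternative 2 | C8 allylic alcohol with C9=C10 alkene, precursor of A3 | O[C@@H]1CC[C@@H]2C(C)(C)C[C@@H](O[Si](C)(C)C(C)(C)C)CC2=C1
A5 | alternative 3 | trans-fused 4,4,8,10-tetramethyl-Δ7-octalin-6,9-dione with C2=C3 silyl enol ether | O=C1C(C)=CC(=O)[C@@H]2C(C)(C)C=C(O[Si](C)(C)C(C)(C)C)C[C@@]12C
A6 | alternative 3 | 2,6-dimethyl-1,4-benzoquinone | CC1=CC(=O)C=C(C)C1=O
A7 | alternative 3 | 2-(tert-butyldimethylsilyloxy)-4-methylpenta-1,3-diene | C=C(O[Si](C)(C)C(C)(C)C)C=C(C)C
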